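Its constants are invented; the flask was simulated.

Follow the reagent.

| setting | oak | elm | larch |
|---|---|---|---|
| starting material | 1.0 mM (fed, over 50 s) | 1.0 mM (fed, over 50 s) | 1.0 mM (fed, over 50 s) |
| reagent | 0.950 mM | 0.950 mM | 0.950 mM |
| free catalyst | 10 µM | 15 µM | 25 µM |
| second catalyst | 1.0 µM | 1.0 µM | 1.0 µM |
| time | 2.5 min | 2.5 min | 2.5 min |

    starting material + free catalyst ⇌ free catalyst + intermediate (K1 = 2.9, k1 = 6200 /M/s)
    reagent + second catalyst + intermediate → second catalyst + product (k2 = 6.1 × 10⁷ /M²/s)

- "hardly changes" means that all values lie within two and a half points (for a concentration: within two and a half percent of the largest)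
- run time (oak): 2.5 min

1. amount of product at the end, in percent of the starting material charged for oak, elm, larch, in this order
2. the course of these numbers from the first flask to the last (rises all the way / rises, then falls / falls, then rises / hardly changes / falls all the way)

Open the ledger with the limiting reagent: 0.950 mM of reagent stands against 1.0 mM of starting material. Each product costs one reagent and one intermediate, so a surplus d = 0.0500 mM of starting material finds no partner.

Call starting material plus intermediate the pool, and assume the first step keeps it at equilibrium, with a share f = 74.4% as intermediate. Let H be the logarithm to base ten of pool over reagent. Both lose the same amount, so their difference stays d. Under that assumption H rises steadily: the ledger climb s, the second step's constant times second catalyst times f times d, divided by 2.3, is 0.0592 /min.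

H starts at 0.0223. Treat the feed as one dose at its midpoint, then subtract the first step's relaxation time, which is 12.0 s in oak. That is shorter than the intermediate's lifetime in the second step with reagent as charged, 17.3 s, but not by much, so the assumption is fair rather than close in oak. Oak's clock is then 113 s, and H ends at 0.134.

| Oak's ledger, my reckoning | Amount |
|---|---|
| Reagent charged | 0.950 mM |
| Unreacted, from (reagent + d)/reagent = 1.36 | 0.139 mM |
| Turned into product | 0.811 mM |

The books close. With each flask's own relaxation time, I commit to 81.1% for oak, 81.6% for elm and 81.9% for larch. Held against the two and a half points allowed, the spread of 0.80 percentage points gives this course: hardly changes.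

The forecast gives 79.4%, 80.4% and 81.2%, hardly changes, on the grounds that “the three flasks converge”. My oak stands 1.7 points above it.

The flasks give 79.4%, 80.5% and 81.2%: hardly changes. In oak, by the end of the feed at 0.833 min, the second step had made 32.9% product, with 29.4% standing as intermediate; it ran on while reagent fell to 16% of its charge at 2.5 min. Oak's product puts H at 0.121, which by the climb s is 13.2 s behind my clock. Larch's product puts H at 0.134, against my 0.141, which is 6.62 s behind.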